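**Retrosynthetic overview**

1. The last step closes the 14-membered ring and the cis-lactone together: the C1–C2 bond is formed by iridium-catalysed coupling of the C2 allylic alcohol (through its enal) with a 2-(methoxycarbonyl)allyl acetate, followed by lactonisation.
2. C14–C1 (fragment union): Stille coupling of a (12Z)-allylic chloride with an (E)-β-stannyl acrylate (east fragment, from methyl 2-(hydroxymethyl)acrylate).
3. The 12Z alkene comes from syn-carbocupration of a C11 ynoate. The 1,2-dioxane (first permanent ring) comes from perhydrolysis of a 7R,8R epoxide at C8, then SN2 of the peroxide on a C11 propargylic mesylate.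
4. The C11 carbinol comes from zinc/ProPhenol addition of methyl propiolate to an aldehyde. C4–C5 comes from B-alkyl Suzuki coupling of a hydroborated vinyl epoxide with an (E)-iodobutenyl silyl ether (west fragment, from but-2-yn-1-ol).
5. The vinyl epoxide comes from Shi epoxidation of a dienol made from pent-4-yn-1-ol. Ring order: oxirane (temporary), then 1,2-dioxane, then carbocycle and lactone in one step.

Notation: locants C1–C20 are cembrane positions of the target (C1 ring-fusion CH carrying C15(=C17H2)–C16(=O)O; C2 lactone O–CH; C3=C4; C7 acetoxy; C8 and C11 peroxide carbons; C12=C13).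

Assumption: in the three ligand-controlled steps (2, 7, 21) the ligand antipode is defined by the stereodescriptor stated for the product; if a named antipode gives the opposite sense in practice, its enantiomer is used.

**Route**

Step 1
Reactants: 1 pent-4-yn-1-ol; 2 bromoethene (vinyl bromide)
Product: 4 (4E)-4-methylhepta-4,6-dien-1-ol, via alkenylalane 3 (not isolated)
Conditions: Me3Al (3 equiv), Cp2ZrCl2 (0.25 equiv), CH2Cl2, 0 °C to rt; then 2, ZnCl2 (0.2 equiv), Pd(PPh3)4 (3 mol %), THF, rt; aq. HCl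
Reagents that add atoms: trimethylaluminium, C[Al](C)C
Why: Negishi carboalumination adds Me–Al syn across the alkyne with methyl on the internal carbon, and the alkenylalane then cross-couples with retention (Negishi coupling), which fixes the E trisubstituted alkene.

Step 2
Reactants: 4 (4E)-4-methylhepta-4,6-dien-1-ol
Product: 5 3-[(2R,3R)-3-ethenyl-2-methyloxiran-2-yl]propan-1-ol
Conditions: D-fructose-derived Shi ketone (30 mol %), KHSO5 (as 2KHSO5·KHSO4·K2SO4), K2CO3, Bu4NHSO4, MeCN–dimethoxymethane–aq. borate buffer (pH 10.5), −10 to 0 °C; base-washed silica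
Reagents that add atoms: potassium peroxymonosulfate, [K+].[O-]S(=O)(=O)OO
Why: Shi epoxidation, in which the chiral dioxirane attacks only the electron-rich trisubstituted alkene of the diene through the spiro transition state and sets both oxirane centres (R,R = C7, C8); the basic medium keeps the 4,5-epoxy alcohol from cyclising.

Step 3
Reactants: 6 but-2-yn-1-ol
Product: 7 tert-butyl(but-2-yn-1-yloxy)diphenylsilane
Conditions: TBDPSCl, imidazole, DMF, rt
Reagents that add atoms: tert-butyl(chloro)diphenylsilane, CC(C)(C)[Si](Cl)(c1ccccc1)c1ccccc1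
Why: Standard silylation; the bulky silyl ether later steers the zirconium away from C2 and survives every step up to step 20.

Step 4
Reactants: 7 tert-butyl(but-2-yn-1-yloxy)diphenylsilane
Product: 9 tert-butyl{[(2E)-3-iodobut-2-en-1-yl]oxy}diphenylsilane, via alkenylzirconocene 8 (not isolated)
Conditions: Cp2Zr(H)Cl (1.5 equiv), THF, rt to 40 °C; then I2, 0 °C
Reagents that add atoms: iodine, II
Why: Hydrozirconation is a syn addition that, after equilibration with excess hydride, places zirconium on the methyl-bearing carbon remote from the bulky CH2OSi group; iodinolysis with retention gives the E iodide.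

Step 5
Reactants: 5 3-[(2R,3R)-3-ethenyl-2-methyloxiran-2-yl]propan-1-ol; 9 tert-butyl{[(2E)-3-iodobut-2-en-1-yl]oxy}diphenylsilane
Product: 11 3-[(2R,3R)-3-{(3E)-5-[tert-butyl(diphenyl)silyl]oxy-3-methylpent-3-en-1-yl}-2-methyloxiran-2-yl]propan-1-ol, via B-alkyl-9-BBN adduct 10 (not isolated)
Conditions: 9-BBN (2.3 equiv), THF, 0 °C to rt; then 9, Pd(dppf)Cl2 (5 mol %), AsPh3 (10 mol %), Cs2CO3 (3 equiv), DMF–THF–H2O, rt
Reagents that add atoms: none
Why: B-alkyl Suzuki–Miyaura coupling, in which 9-BBN hydroborates only the terminal vinyl group at its CH2 end (the alcohol is tied up as a borinate) and the alkylborane couples with the alkenyl iodide with retention of E geometry; the epoxide centres are untouched and the second trisubstituted alkene appears only after the epoxidation.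

Step 6
Reactants: 11 the epoxy alcohol from step 5
Product: 12 3-[(2R,3R)-3-{(3E)-5-[tert-butyl(diphenyl)silyl]oxy-3-methylpent-3-en-1-yl}-2-methyloxiran-2-yl]propanal
Conditions: Dess–Martin periodinane, NaHCO3, CH2Cl2, 0 °C to rt
Reagents that add atoms: none
Why: Dess–Martin oxidation under bicarbonate buffering, so the epoxide is not opened by the alcohol or by acetic acid.

Step 7
Reactants: 12 the epoxy aldehyde from step 6; 13 methyl propiolate
Product: 14 methyl (4S)-4-hydroxy-6-[(2R,3R)-3-{(3E)-5-[tert-butyl(diphenyl)silyl]oxy-3-methylpent-3-en-1-yl}-2-methyloxiran-2-yl]hex-2-ynoate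
Conditions: Me2Zn (3 equiv), (R,R)-ProPhenol (20 mol %), Ph3PO (40 mol %), toluene, 0 to 4 °C
Reagents that add atoms: none
Why: Trost ProPhenol zinc alkynylation, in which the dinuclear zinc catalyst delivers the alkynylzinc to one aldehyde face and sets C11 as S (the precursor configuration needed for the later inversion); epoxide, silyl ether and alkene are inert to Me2Zn.

Step 8
Reactants: 14 the propargylic alcohol from step 7
Product: 15 methyl (4S)-4-(methanesulfonyloxy)-6-[(2R,3R)-3-{(3E)-5-[tert-butyl(diphenyl)silyl]oxy-3-methylpent-3-en-1-yl}-2-methyloxiran-2-yl]hex-2-ynoate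
Conditions: MsCl, Et3N, CH2Cl2, −20 °C
Reagents that add atoms: methanesulfonyl chloride, CS(=O)(=O)Cl
Why: O-sulfonylation with retention; a propargylic mesylate on an electron-poor alkyne is SN2-active but does not ionise.

Step 9
Reactants: 15 the propargylic mesylate from step 8
Product: 17 methyl 3-[(3R,6S)-6-{(1R,4E)-6-[tert-butyl(diphenyl)silyl]oxy-1-hydroxy-4-methylhex-4-en-1-yl}-6-methyl-1,2-dioxan-3-yl]prop-2-ynoate, via hydroperoxy mesylate 16 (not isolated)
Conditions: H2O2 (anhydrous, 2 M in Et2O, 3 equiv), H3PMo12O40 (5 mol %), Et2O, 0 °C; then MnO2 (destroys excess H2O2), 0 °C; then K2CO3, 18-crown-6, 0 °C to rt, 0.01 M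
Reagents that add atoms: hydrogen peroxide, OO
Why: Acid-catalysed perhydrolysis opens the epoxide at the tertiary C8 with inversion (8R to 8S, C7–OH retained), and the peroxide anion then displaces the mesylate in a 6-exo-tet SN2 with inversion (11S to 11R), giving the dioxane with the C7 chain and the C11 substituent cis (epoxide perhydrolysis and intramolecular alkylation of a hydroperoxide).

Step 10
Reactants: 17 the dioxanyl ynoate from step 9
Product: 18 methyl (2Z)-3-[(3R,6S)-6-{(1R,4E)-6-[tert-butyl(diphenyl)silyl]oxy-1-hydroxy-4-methylhex-4-en-1-yl}-6-methyl-1,2-dioxan-3-yl]but-2-enoate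
Conditions: Me2CuLi (3 equiv, from MeLi and CuI), THF, −78 °C, 30 min; MeOH then aq. NH4Cl at −78 °C
Reagents that add atoms: lithium dimethylcuprate, [Li+].C[Cu-]C
Why: Syn-carbocupration of the ynoate (conjugate addition) puts methyl on C12 and, after protonation at −78 °C, leaves the dioxane carbon cis to the ester, which is the 12Z geometry; the fast low-temperature addition is expected to outrun attack on the dialkyl peroxide.

Step 11
Reactants: 18 the Z-enoate from step 10
Product: 19 (2Z)-3-[(3R,6S)-6-{(1R,4E)-6-[tert-butyl(diphenyl)silyl]oxy-1-hydroxy-4-methylhex-4-en-1-yl}-6-methyl-1,2-dioxan-3-yl]but-2-en-1-ol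
Conditions: i-Bu2AlH (4.5 equiv), CH2Cl2, −78 °C; aq. KNaC4H4O6 (potassium sodium tartrate)
Reagents that add atoms: none
Why: 1,2-Reduction of the conjugated ester to the allylic alcohol without touching the alkene geometry; dialkyl peroxides survive this hydride at −78 °C.

Step 12
Reactants: 19 the diol from step 11
Product: 21 (1R,4E)-6-[tert-butyl(diphenyl)silyl]oxy-1-{(3S,6R)-6-[(2Z)-4-chlorobut-2-en-2-yl]-3-methyl-1,2-dioxan-3-yl}-4-methylhex-4-en-1-ol, via allylic mesylate 20 (not isolated)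
Conditions: MsCl (1.1 equiv), 2,4,6-collidine, LiCl (5 equiv), DMF, 0 °C
Reagents that add atoms: methanesulfonyl chloride, CS(=O)(=O)Cl; lithium chloride, [Li+].[Cl-]
Why: Collington–Meyers chlorination, in which only the primary allylic alcohol is mesylated and displaced by chloride (SN2, no allylic shift, Z retained) while the hindered C7 alcohol is left.

Step 13
Reactants: 22 methyl 2-(hydroxymethyl)acrylate
Product: 23 methyl 2-({[tert-butyl(dimethyl)silyl]oxy}methyl)acrylate
Conditions: TBSCl, imidazole, CH2Cl2, 0 °C to rt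
Reagents that add atoms: tert-butyl(chloro)dimethylsilane, CC(C)(C)[Si](C)(C)Cl
Why: Silylation; the free alcohol would otherwise close to a glycidate in step 15.

Step 14
Reactants: 23 the silyl ether from step 13
Product: 24 methyl 2,3-dibromo-2-({[tert-butyl(dimethyl)silyl]oxy}methyl)propanoate (racemic)
Conditions: Br2, CH2Cl2, 0 °C to rt
Reagents that add atoms: bromine, BrBr
Why: Electrophilic bromine addition to the acrylate; the new centre is racemic and is destroyed in step 15.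

Step 15
Reactants: 24 the dibromide from step 14
Product: 25 methyl (2E)-3-bromo-2-({[tert-butyl(dimethyl)silyl]oxy}methyl)acrylate
Conditions: DBU, CH2Cl2, 0 °C to rt
Reagents that add atoms: none
Why: E2 dehydrobromination removes a CH2Br proton together with the tertiary bromide (as in the 3-bromomethacrylate synthesis) and gives the conjugated bromoalkene with Br trans to the ester; this geometry is not transmitted to the target because it is lost at the allyl-metal stage.

Step 16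
Reactants: 25 the bromoacrylate from step 15
Product: 26 methyl (2E)-2-({[tert-butyl(dimethyl)silyl]oxy}methyl)-3-(tributylstannyl)acrylate
Conditions: (Bu3Sn)2 (1.2 equiv), Pd(PPh3)4 (5 mol %), toluene, 100 °C
Reagents that add atoms: hexabutyldistannane, CCCC[Sn](CCCC)(CCCC)[Sn](CCCC)(CCCC)CCCC
Why: Palladium-catalysed stannylation of an alkenyl bromide (oxidative addition, Sn–Sn transmetalation, reductive elimination) with retention.

Step 17
Reactants: 26 the stannyl silyl ether from step 16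
Product: 27 methyl (2E)-2-(hydroxymethyl)-3-(tributylstannyl)acrylate
Conditions: HF·pyridine, pyridine, THF, 0 °C
Reagents that add atoms: none
Why: Fluoride cleaves the silyl ether; the electron-poor alkenylstannane resists protodestannylation under buffered HF.

Step 18
Reactants: 21 the allylic chloride from step 12; 27 the stannyl acrylate from step 17
Product: 28 methyl (2E,5Z)-2-(hydroxymethyl)-6-[(3R,6S)-6-{(1R,4E)-6-[tert-butyl(diphenyl)silyl]oxy-1-hydroxy-4-methylhex-4-en-1-yl}-6-methyl-1,2-dioxan-3-yl]hepta-2,5-dienoate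
Conditions: Pd2(dba)3 (2.5 mol %), P(2-furyl)3 (10 mol %), NMP, rt to 40 °C
Reagents that add atoms: none
Why: Stille allyl–alkenyl coupling, in which zerovalent palladium ionises the chloride and the alkenyl group is delivered to the unhindered CH2 terminus; both alkene geometries are retained because syn–anti isomerisation would need a σ-complex at the fully substituted terminus, and the neutral conditions spare the peroxide and free alcohols.

Step 19
Reactants: 28 the diol from step 18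
Product: 29 methyl (2E,5Z)-2-(acetoxymethyl)-6-[(3R,6S)-6-{(1R,4E)-1-acetoxy-6-[tert-butyl(diphenyl)silyl]oxy-4-methylhex-4-en-1-yl}-6-methyl-1,2-dioxan-3-yl]hepta-2,5-dienoate
Conditions: Ac2O (4 equiv), pyridine, DMAP (0.2 equiv), CH2Cl2, 0 °C to rt
Reagents that add atoms: acetic anhydride, CC(=O)OC(C)=O
Why: One acetylation installs the C7 acetate of the target (retention) and turns the primary allylic alcohol into the leaving group for step 21.

Step 20
Reactants: 29 the bis-acetate from step 19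
Product: 30 methyl (2E,5Z)-2-(acetoxymethyl)-6-[(3R,6S)-6-{(1R,4E)-1-acetoxy-6-hydroxy-4-methylhex-4-en-1-yl}-6-methyl-1,2-dioxan-3-yl]hepta-2,5-dienoate
Conditions: HF·pyridine, pyridine, THF, 0 °C to rt
Reagents that add atoms: none
Why: Buffered fluoride desilylation; it is not basic, so the acetates and the allylic peroxide C–H are safe.

Step 21
Reactants: 30 the seco allylic alcohol from step 20
Product: 33 (1R,2R,3E,7R,8S,11R,12Z)-7-acetoxy-8,11-epidioxycembra-3,12,15(17)-trien-16,2-olide (the target), via enal acetate 31 (not isolated), via macrocyclic hydroxy ester 32 (not isolated)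
Conditions: [Ir(cod)Cl]2 (5 mol %), (S)-SEGPHOS (10 mol %), 4-cyano-3-nitrobenzoic acid (20 mol %), Cs2CO3 (40 mol %), THF, 70 °C, syringe-pump addition of 30 to 2 mM; then PPTS (cat.), rt if lactonisation is incomplete
Reagents that add atoms: none
Why: Proposed new method: a macrocyclising iridium-catalysed transfer-hydrogenative 2-(alkoxycarbonyl)allylation, in which the cyclometalated trivalent iridium C,O-benzoate dehydrogenates the C2 allylic alcohol to enal 31, the resulting monovalent iridium ionises the allylic acetate, and the (methoxycarbonyl)allyl–iridium adds through a closed chair transition state (Z σ-allyl, syn adduct, hence cis C1/C2) to the aldehyde Si face chosen by the ligand (2R, 1R) before the alkoxide lactonises onto the methyl ester; it needs no stoichiometric reductant, so the O–O bond is not exposed to low-valent metal, and the closest known reaction type is the intermolecular iridium-catalysed 2-(alkoxycarbonyl)allylation of primary alcohols to cis-α-methylene-γ-butyrolactones, which has not been used to close a ring.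

**Compound list**

1 | pent-4-yn-1-ol | C#CCCCO | starting material
2 | bromoethene | C=CBr | starting material
3 | (E)-[5-(dimethylaluminiooxy)-2-methylpent-1-en-1-yl]dimethylalane | C[Al](C)OCCC/C(C)=C/[Al](C)C | intermediate
4 | (4E)-4-methylhepta-4,6-dien-1-ol | C=C/C=C(\C)CCCO | intermediate
5 | 3-[(2R,3R)-3-ethenyl-2-methyloxiran-2-yl]propan-1-ol | C=C[C@@H]1[C@@](C)(CCCO)O1 | intermediate
6 | but-2-yn-1-ol | CC#CCO | starting material
7 | tert-butyl(but-2-yn-1-yloxy)diphenylsilane | CC#CCO[Si](c1ccccc1)(c1ccccc1)C(C)(C)C | intermediate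
8 | chlorobis(cyclopentadienyl)[(2E)-4-{[tert-butyl(diphenyl)silyl]oxy}but-2-en-2-yl]zirconium | C/C(=C\CO[Si](c1ccccc1)(c1ccccc1)C(C)(C)C)[Zr](Cl)(C1C=CC=C1)C1C=CC=C1 | intermediate
9 | tert-butyl{[(2E)-3-iodobut-2-en-1-yl]oxy}diphenylsilane | C/C(I)=C\CO[Si](c1ccccc1)(c1ccccc1)C(C)(C)C | intermediate
10 | 9-{2-[(2R,3R)-3-methyl-3-(3-(9-borabicyclo[3.3.1]nonan-9-yloxy)propyl)oxiran-2-yl]ethyl}-9-borabicyclo[3.3.1]nonane | B1(CC[C@@H]2[C@@](C)(CCCOB3C4CCCC3CCC4)O2)C2CCCC1CCC2 | intermediate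
11 | 3-[(2R,3R)-3-{(3E)-5-[tert-butyl(diphenyl)silyl]oxy-3-methylpent-3-en-1-yl}-2-methyloxiran-2-yl]propan-1-ol | CC(C)(C)[Si](c1ccccc1)(c1ccccc1)OC/C=C(\C)CC[C@@H]1[C@@](C)(CCCO)O1 | intermediate
12 | 3-[(2R,3R)-3-{(3E)-5-[tert-butyl(diphenyl)silyl]oxy-3-methylpent-3-en-1-yl}-2-methyloxiran-2-yl]propanal | CC(C)(C)[Si](c1ccccc1)(c1ccccc1)OC/C=C(\C)CC[C@@H]1[C@@](C)(CCC=O)O1 | intermediate
13 | methyl propiolate | C#CC(=O)OC | starting material
14 | methyl (4S)-4-hydroxy-6-[(2R,3R)-3-{(3E)-5-[tert-butyl(diphenyl)silyl]oxy-3-methylpent-3-en-1-yl}-2-methyloxiran-2-yl]hex-2-ynoate | CC(C)(C)[Si](c1ccccc1)(c1ccccc1)OC/C=C(\C)CC[C@@H]1[C@@](C)(CC[C@H](O)C#CC(=O)OC)O1 | intermediate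
15 | methyl (4S)-4-(methanesulfonyloxy)-6-[(2R,3R)-3-{(3E)-5-[tert-butyl(diphenyl)silyl]oxy-3-methylpent-3-en-1-yl}-2-methyloxiran-2-yl]hex-2-ynoate | CC(C)(C)[Si](c1ccccc1)(c1ccccc1)OC/C=C(\C)CC[C@@H]1[C@@](C)(CC[C@H](OS(C)(=O)=O)C#CC(=O)OC)O1 | intermediate
16 | methyl (4S,7S,8R,11E)-13-[tert-butyl(diphenyl)silyl]oxy-7-hydroperoxy-8-hydroxy-4-(methanesulfonyloxy)-7,11-dimethyltridec-11-en-2-ynoate | CC(C)(C)[Si](c1ccccc1)(c1ccccc1)OC/C=C(\C)CC[C@@H](O)[C@@](C)(OO)CC[C@H](OS(C)(=O)=O)C#CC(=O)OC | intermediate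
17 | methyl 3-[(3R,6S)-6-{(1R,4E)-6-[tert-butyl(diphenyl)silyl]oxy-1-hydroxy-4-methylhex-4-en-1-yl}-6-methyl-1,2-dioxan-3-yl]prop-2-ynoate | CC(C)(C)[Si](c1ccccc1)(c1ccccc1)OC/C=C(\C)CC[C@@H](O)[C@]2(C)CC[C@@H](OO2)C#CC(=O)OC | intermediate
18 | methyl (2Z)-3-[(3R,6S)-6-{(1R,4E)-6-[tert-butyl(diphenyl)silyl]oxy-1-hydroxy-4-methylhex-4-en-1-yl}-6-methyl-1,2-dioxan-3-yl]but-2-enoate | CC(C)(C)[Si](c1ccccc1)(c1ccccc1)OC/C=C(\C)CC[C@@H](O)[C@]2(C)CC[C@@H](OO2)/C(C)=C\C(=O)OC | intermediate
19 | (2Z)-3-[(3R,6S)-6-{(1R,4E)-6-[tert-butyl(diphenyl)silyl]oxy-1-hydroxy-4-methylhex-4-en-1-yl}-6-methyl-1,2-dioxan-3-yl]but-2-en-1-ol | CC(C)(C)[Si](c1ccccc1)(c1ccccc1)OC/C=C(\C)CC[C@@H](O)[C@]2(C)CC[C@@H](OO2)/C(C)=C\CO | intermediate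
20 | (2Z)-3-[(3R,6S)-6-{(1R,4E)-6-[tert-butyl(diphenyl)silyl]oxy-1-hydroxy-4-methylhex-4-en-1-yl}-6-methyl-1,2-dioxan-3-yl]but-2-en-1-yl methanesulfonate | CC(C)(C)[Si](c1ccccc1)(c1ccccc1)OC/C=C(\C)CC[C@@H](O)[C@]2(C)CC[C@@H](OO2)/C(C)=C\COS(C)(=O)=O | intermediate
21 | (1R,4E)-6-[tert-butyl(diphenyl)silyl]oxy-1-{(3S,6R)-6-[(2Z)-4-chlorobut-2-en-2-yl]-3-methyl-1,2-dioxan-3-yl}-4-methylhex-4-en-1-ol | CC(C)(C)[Si](c1ccccc1)(c1ccccc1)OC/C=C(\C)CC[C@@H](O)[C@]2(C)CC[C@@H](OO2)/C(C)=C\CCl | intermediate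
22 | methyl 2-(hydroxymethyl)acrylate | C=C(CO)C(=O)OC | starting material
23 | methyl 2-({[tert-butyl(dimethyl)silyl]oxy}methyl)acrylate | C=C(CO[Si](C)(C)C(C)(C)C)C(=O)OC | intermediate
24 | methyl 2,3-dibromo-2-({[tert-butyl(dimethyl)silyl]oxy}methyl)propanoate (racemic) | COC(=O)C(Br)(CBr)CO[Si](C)(C)C(C)(C)C | intermediate
25 | methyl (2E)-3-bromo-2-({[tert-butyl(dimethyl)silyl]oxy}methyl)acrylate | Br/C=C(\CO[Si](C)(C)C(C)(C)C)C(=O)OC | intermediate
26 | methyl (2E)-2-({[tert-butyl(dimethyl)silyl]oxy}methyl)-3-(tributylstannyl)acrylate | CCCC[Sn](CCCC)(CCCC)/C=C(\CO[Si](C)(C)C(C)(C)C)C(=O)OC | intermediate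
27 | methyl (2E)-2-(hydroxymethyl)-3-(tributylstannyl)acrylate | CCCC[Sn](CCCC)(CCCC)/C=C(\CO)C(=O)OC | intermediate
28 | methyl (2E,5Z)-2-(hydroxymethyl)-6-[(3R,6S)-6-{(1R,4E)-6-[tert-butyl(diphenyl)silyl]oxy-1-hydroxy-4-methylhex-4-en-1-yl}-6-methyl-1,2-dioxan-3-yl]hepta-2,5-dienoate | CC(C)(C)[Si](c1ccccc1)(c1ccccc1)OC/C=C(\C)CC[C@@H](O)[C@]2(C)CC[C@@H](OO2)/C(C)=C\C/C=C(\CO)C(=O)OC | intermediate
29 | methyl (2E,5Z)-2-(acetoxymethyl)-6-[(3R,6S)-6-{(1R,4E)-1-acetoxy-6-[tert-butyl(diphenyl)silyl]oxy-4-methylhex-4-en-1-yl}-6-methyl-1,2-dioxan-3-yl]hepta-2,5-dienoate | CC(C)(C)[Si](c1ccccc1)(c1ccccc1)OC/C=C(\C)CC[C@@H](OC(C)=O)[C@]2(C)CC[C@@H](OO2)/C(C)=C\C/C=C(\COC(C)=O)C(=O)OC | intermediate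
30 | methyl (2E,5Z)-2-(acetoxymethyl)-6-[(3R,6S)-6-{(1R,4E)-1-acetoxy-6-hydroxy-4-methylhex-4-en-1-yl}-6-methyl-1,2-dioxan-3-yl]hepta-2,5-dienoate | OC/C=C(\C)CC[C@@H](OC(C)=O)[C@]2(C)CC[C@@H](OO2)/C(C)=C\C/C=C(\COC(C)=O)C(=O)OC | intermediate
31 | methyl (2E,5Z)-2-(acetoxymethyl)-6-[(3R,6S)-6-{(1R,4E)-1-acetoxy-4-methyl-6-oxohex-4-en-1-yl}-6-methyl-1,2-dioxan-3-yl]hepta-2,5-dienoate | O=C/C=C(\C)CC[C@@H](OC(C)=O)[C@]2(C)CC[C@@H](OO2)/C(C)=C\C/C=C(\COC(C)=O)C(=O)OC | intermediate
32 | methyl 2-[(1R,2R,3E,7R,8S,11R,12Z)-7-acetoxy-8,11-epidioxy-2-hydroxy-4,8,12-trimethylcyclotetradeca-3,12-dien-1-yl]acrylate (cembrane locants; seco-lactone of the target) | C=C(C(=O)OC)[C@@H]1[C@H](O)/C=C(\C)CC[C@@H](OC(C)=O)[C@]2(C)CC[C@@H](OO2)/C(C)=C\C1 | intermediate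
33 | (1R,2R,3E,7R,8S,11R,12Z)-7-acetoxy-8,11-epidioxycembra-3,12,15(17)-trien-16,2-olide | C=C1C(=O)O[C@@H]2/C=C(\C)CC[C@@H](OC(C)=O)[C@]3(C)CC[C@@H](OO3)/C(C)=C\C[C@H]12 | target

**Step count and risks**

Total step count: 21. Longest linear sequence: 14 steps (1, 2, 5–12, 18–21); the west branch (3, 4) joins at step 5 and the east branch (13–17) at step 18.

The three steps most likely to fail:

Step 21 (the proposed new step). The iridium hydride or the carbonate at 70 °C may cleave the dioxane, the allylic peroxide C–O may compete with the acetate for monovalent iridium, or the catalyst may not turn over at high dilution. The fallback is the known intramolecular Barbier allylation of an aldehyde by a 2-(bromomethyl)acrylate, and it sets out from 28. The primary allylic alcohol is converted to the bromide (MsCl, Et3N, −20 °C; then LiBr, THF) to give methyl (2Z,5Z)-2-(bromomethyl)-6-[(3R,6S)-6-{(1R,4E)-6-[tert-butyl(diphenyl)silyl]oxy-1-hydroxy-4-methylhex-4-en-1-yl}-6-methyl-1,2-dioxan-3-yl]hepta-2,5-dienoate F1. The C7 alcohol is acetylated without nucleophilic amine (Ac2O, Sc(OTf)3 cat., MeCN, −20 °C) to give the bromo acetate F2. HF·pyridine gives the allylic alcohol F3, and MnO2 in CH2Cl2 gives the enal bromide F4. Indium powder (THF–aq. NH4Cl, 1 mM, rt) closes the ring through the cyclic allylindium transition state (syn adduct) and the route is rejoined at 32, which lactonises to 33. Facial selectivity is then substrate-controlled, so C1/C2 diastereomers may have to be separated.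

Step 9. The mesylate may not survive the acidic perhydrolysis, residual H2O2 or the peroxide anion may add to the ynoate, or the epoxide may open with loss of configuration. The fallback reverses the polarity of the ring closure and sets out from 15. Intermolecular SN2 with 2-methoxyprop-2-yl hydroperoxide (CsOH·H2O, DMF, 0 °C; inversion at C11) gives the peroxyketal methyl (4R)-4-[(2-methoxypropan-2-yl)peroxy]-6-[(2R,3R)-3-{(3E)-5-[tert-butyl(diphenyl)silyl]oxy-3-methylpent-3-en-1-yl}-2-methyloxiran-2-yl]hex-2-ynoate F5. Camphorsulfonic acid in wet CH2Cl2–MeOH unmasks the secondary hydroperoxide F6, which under the same acid opens the epoxide 6-exo at the tertiary C8 with inversion. The route is rejoined at 17 with the same configuration, because both inversions are the same as in the main step.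

Step 10. The cuprate may reduce the O–O bond or expel the propargylic peroxide (allene formation). The fallback avoids organocopper by bringing in the Z-alkenyl unit intact through a peroxycarbenium ion, and it sets out from 12. H2O2 with H3PMo12O40 in Et2O opens the epoxide at C8, and the hydroperoxide adds to the aldehyde to give the cyclic peroxy-hemiacetal (6S)-6-{(1R,4E)-6-[tert-butyl(diphenyl)silyl]oxy-1-hydroxy-4-methylhex-4-en-1-yl}-6-methyl-1,2-dioxan-3-ol F7. Ac2O, pyridine and DMAP give the diacetate F8, which already carries the C7 acetate. In parallel, 6 is converted with NaAlH2(OCH2CH2OMe)2 and then I2 to (2Z)-3-iodobut-2-en-1-ol F9, silylated (TBSCl, imidazole) to the TBS ether F10, and turned (t-BuLi, −78 °C; B(OMe)3; aq. KHF2) into potassium (E)-[4-{[tert-butyl(dimethyl)silyl]oxy}but-2-en-2-yl]trifluoroborate F11. BF3·OEt2 in CH2Cl2–MeCN at −40 °C ionises F8, and axial attack of F11 (retention of alkene geometry, attack cis to the larger pseudo-equatorial C8 substituent) gives the 3-alkenyl-1,2-dioxane F12; the C11 epimer is removed by chromatography. HF·pyridine at 0 °C removes only the TBS group to give the allylic alcohol F13, and K2CO3 in MeOH removes the acetate. The route is rejoined at 19.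

**Further compounds**

F1 | step 21 | methyl (2Z,5Z)-2-(bromomethyl)-6-[(3R,6S)-6-{(1R,4E)-6-[tert-butyl(diphenyl)silyl]oxy-1-hydroxy-4-methylhex-4-en-1-yl}-6-methyl-1,2-dioxan-3-yl]hepta-2,5-dienoate | CC(C)(C)[Si](c1ccccc1)(c1ccccc1)OC/C=C(\C)CC[C@@H](O)[C@]2(C)CC[C@@H](OO2)/C(C)=C\C/C=C(\CBr)C(=O)OC
F2 | step 21 | methyl (2Z,5Z)-2-(bromomethyl)-6-[(3R,6S)-6-{(1R,4E)-1-acetoxy-6-[tert-butyl(diphenyl)silyl]oxy-4-methylhex-4-en-1-yl}-6-methyl-1,2-dioxan-3-yl]hepta-2,5-dienoate | CC(C)(C)[Si](c1ccccc1)(c1ccccc1)OC/C=C(\C)CC[C@@H](OC(C)=O)[C@]2(C)CC[C@@H](OO2)/C(C)=C\C/C=C(\CBr)C(=O)OC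
F3 | step 21 | methyl (2Z,5Z)-2-(bromomethyl)-6-[(3R,6S)-6-{(1R,4E)-1-acetoxy-6-hydroxy-4-methylhex-4-en-1-yl}-6-methyl-1,2-dioxan-3-yl]hepta-2,5-dienoate | OC/C=C(\C)CC[C@@H](OC(C)=O)[C@]2(C)CC[C@@H](OO2)/C(C)=C\C/C=C(\CBr)C(=O)OC
F4 | step 21 | methyl (2Z,5Z)-2-(bromomethyl)-6-[(3R,6S)-6-{(1R,4E)-1-acetoxy-4-methyl-6-oxohex-4-en-1-yl}-6-methyl-1,2-dioxan-3-yl]hepta-2,5-dienoate | O=C/C=C(\C)CC[C@@H](OC(C)=O)[C@]2(C)CC[C@@H](OO2)/C(C)=C\C/C=C(\CBr)C(=O)OC
F5 | step 9 | methyl (4R)-4-[(2-methoxypropan-2-yl)peroxy]-6-[(2R,3R)-3-{(3E)-5-[tert-butyl(diphenyl)silyl]oxy-3-methylpent-3-en-1-yl}-2-methyloxiran-2-yl]hex-2-ynoate | CC(C)(C)[Si](c1ccccc1)(c1ccccc1)OC/C=C(\C)CC[C@@H]1[C@@](C)(CC[C@@H](OOC(C)(C)OC)C#CC(=O)OC)O1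
F6 | step 9 | methyl (4R)-4-hydroperoxy-6-[(2R,3R)-3-{(3E)-5-[tert-butyl(diphenyl)silyl]oxy-3-methylpent-3-en-1-yl}-2-methyloxiran-2-yl]hex-2-ynoate | CC(C)(C)[Si](c1ccccc1)(c1ccccc1)OC/C=C(\C)CC[C@@H]1[C@@](C)(CC[C@@H](OO)C#CC(=O)OC)O1
F7 | step 10 | (6S)-6-{(1R,4E)-6-[tert-butyl(diphenyl)silyl]oxy-1-hydroxy-4-methylhex-4-en-1-yl}-6-methyl-1,2-dioxan-3-ol (anomer mixture) | CC(C)(C)[Si](c1ccccc1)(c1ccccc1)OC/C=C(\C)CC[C@@H](O)[C@]2(C)CCC(O)OO2
F8 | step 10 | (6S)-6-{(1R,4E)-1-acetoxy-6-[tert-butyl(diphenyl)silyl]oxy-4-methylhex-4-en-1-yl}-6-methyl-1,2-dioxan-3-yl acetate (anomer mixture) | CC(C)(C)[Si](c1ccccc1)(c1ccccc1)OC/C=C(\C)CC[C@@H](OC(C)=O)[C@]2(C)CCC(OC(C)=O)OO2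
F9 | step 10 | (2Z)-3-iodobut-2-en-1-ol | C/C(I)=C/CO
F10 | step 10 | tert-butyl{[(2Z)-3-iodobut-2-en-1-yl]oxy}dimethylsilane | C/C(I)=C/CO[Si](C)(C)C(C)(C)C
F11 | step 10 | potassium (E)-[4-{[tert-butyl(dimethyl)silyl]oxy}but-2-en-2-yl]trifluoroborate | C/C(=C/CO[Si](C)(C)C(C)(C)C)[B-](F)(F)F.[K+]
F12 | step 10 | (1R,4E)-6-[tert-butyl(diphenyl)silyl]oxy-1-{(3S,6R)-6-[(2Z)-4-{[tert-butyl(dimethyl)silyl]oxy}but-2-en-2-yl]-3-methyl-1,2-dioxan-3-yl}-4-methylhex-4-en-1-yl acetate | CC(C)(C)[Si](c1ccccc1)(c1ccccc1)OC/C=C(\C)CC[C@@H](OC(C)=O)[C@]2(C)CC[C@@H](OO2)/C(C)=C\CO[Si](C)(C)C(C)(C)C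
F13 | step 10 | (1R,4E)-6-[tert-butyl(diphenyl)silyl]oxy-1-{(3S,6R)-6-[(2Z)-4-hydroxybut-2-en-2-yl]-3-methyl-1,2-dioxan-3-yl}-4-methylhex-4-en-1-yl acetate | CC(C)(C)[Si](c1ccccc1)(c1ccccc1)OC/C=C(\C)CC[C@@H](OC(C)=O)[C@]2(C)CC[C@@H](OO2)/C(C)=C\CO
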